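The flavone is cut at the C4–C4a bond: ring C is closed last by intramolecular Friedel–Crafts acylation of a 3-aryloxy-2-methoxycinnamic acid (Ruhemann-type chromone synthesis). The step exploits the symmetry of ring A: in the 3,5-bis(allyloxy)-4-methoxyphenoxy unit the two ring carbons ortho to the ether oxygen (future C4a and C8) are equivalent, and each is activated by O1, the C5 oxygen and the C7 oxygen. One operation therefore forms the pyranone ring and only one chromone can arise. The precursor, acid 16, carries ring B with both prenyl groups and all three phenols as allyl ethers; it comes from an enol triflate (ring B) and a phenol (ring A) by vinylic substitution.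

Key step: step 11

Assumption: enol triflate 8 and acrylates 15 to 17 are drawn as the E isomers (carboxyl carbon cis to the oxygen on C3), as expected from a chelated sodium enolate and a stereoretentive addition–elimination. Any Z isomer would be carried along, since step 11 is expected to be stereoconvergent. Keto ester 7 is racemic and its stereocentre is removed in step 4.

Step 1
Reactants: 1 methyl 4-hydroxybenzoate; 2 prenyl bromide (1-bromo-3-methylbut-2-ene)
Product: 4 methyl 4-hydroxy-3,5-bis(3-methylbut-2-enyl)benzoate, via monoprenyl ester 3 (not isolated)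
Conditions: NaH (2.4 equiv), toluene, 0 °C → rt; prenyl bromide (2.3 equiv in all, added in two portions), rt → 40 °C; aq. NH4Cl
Reagents that add atoms: prenyl bromide (second equivalent of 2), CC(C)=CCBr
Why: twofold ortho-C-alkylation of a sodium phenoxide by an allylic bromide in a non-polar solvent, in which the tight ion pair steers the primary carbon of the bromide to a ring carbon next to oxygen, the dienone first formed tautomerises to phenol 3, and the excess NaH turns 3 into its phenoxide, which takes up the second equivalent of the bromide at the other ortho carbon; the para position is blocked by the ester, so the two prenyl groups should enter at C3 and C5.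

Step 2
Reactants: 4 methyl 4-hydroxy-3,5-bis(3-methylbut-2-enyl)benzoate
Product: 5 methyl 4-(allyloxy)-3,5-bis(3-methylbut-2-enyl)benzoate
Conditions: allyl bromide, K2CO3, DMF, rt → 50 °C
Reagents that add atoms: allyl bromide, C=CCBr
Why: Williamson ether synthesis in a polar aprotic solvent, which directs the phenoxide to react at oxygen and masks the phenol that would otherwise cyclise onto the flanking prenyl groups under acid.

Step 3
Reactants: 5 methyl 4-(allyloxy)-3,5-bis(3-methylbut-2-enyl)benzoate; 6 methyl methoxyacetate
Product: 7 methyl 3-[4-(allyloxy)-3,5-bis(3-methylbut-2-enyl)phenyl]-2-methoxy-3-oxopropanoate (racemic)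
Conditions: 6 (2.5 equiv), LiN(SiMe3)2 (3.5 equiv), THF, −78 → 0 °C; aq. NH4Cl
Reagents that add atoms: none
Why: crossed Claisen condensation in which only 6 can form an enolate and 5 can only act as acyl acceptor, driven forward by deprotonation of the acidic keto ester by the excess base.

Step 4
Reactants: 7 methyl 3-[4-(allyloxy)-3,5-bis(3-methylbut-2-enyl)phenyl]-2-methoxy-3-oxopropanoate
Product: 8 methyl (E)-3-[4-(allyloxy)-3,5-bis(3-methylbut-2-enyl)phenyl]-2-methoxy-3-(trifluoromethylsulfonyloxy)acrylate
Conditions: NaH, THF, 0 °C; PhNTf2, 0 °C → rt; aq. NH4Cl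
Reagents that add atoms: N-phenylbis(trifluoromethanesulfonimide), O=S(=O)(N(c1ccccc1)S(=O)(=O)C(F)(F)F)C(F)(F)F
Why: O-sulfonylation of the chelated sodium enolate of a β-keto ester (enol triflate formation), which should place the triflate cis to the ester, with a mild triflyl donor that leaves the prenyl and allyl alkenes alone.

Step 5
Reactants: 9 methyl 3,5-dihydroxy-4-methoxybenzoate
Product: 10 methyl 3,5-bis(allyloxy)-4-methoxybenzoate
Conditions: allyl bromide (2.5 equiv), K2CO3, DMF, rt
Reagents that add atoms: allyl bromide, C=CCBr
Why: twofold Williamson ether synthesis on the two equivalent phenols, keeping ring A symmetric.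

Step 6
Reactants: 10 methyl 3,5-bis(allyloxy)-4-methoxybenzoate
Product: 11 [3,5-bis(allyloxy)-4-methoxyphenyl]methanol
Conditions: LiAlH4, THF, 0 °C; aq. NaOH work-up
Reagents that add atoms: none
Why: hydride reduction of an aryl ester to the benzylic alcohol, to which aryl allyl ethers are inert.

Step 7
Reactants: 11 [3,5-bis(allyloxy)-4-methoxyphenyl]methanol
Product: 12 3,5-bis(allyloxy)-4-methoxybenzaldehyde
Conditions: MnO2, CH2Cl2, rt
Reagents that add atoms: none
Why: selective oxidation of a benzylic alcohol on activated manganese dioxide, which stops at the aldehyde and does not touch the allyl ethers.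

Step 8
Reactants: 12 3,5-bis(allyloxy)-4-methoxybenzaldehyde
Product: 14 3,5-bis(allyloxy)-4-methoxyphenol, via aryl formate 13 (not isolated)
Conditions: 30% aq. H2O2, H2SO4 (cat.), MeOH, rt
Reagents that add atoms: hydrogen peroxide, OO
Why: acid-catalysed Dakin oxidation (Baeyer–Villiger-type aryl migration in the peroxide adduct, favoured by the para methoxy group) followed by methanolysis of the formate in the same flask; hydrogen peroxide alone should not epoxidise the allyl alkenes.

Step 9
Reactants: 8 methyl (E)-3-[4-(allyloxy)-3,5-bis(3-methylbut-2-enyl)phenyl]-2-methoxy-3-(trifluoromethylsulfonyloxy)acrylate; 14 3,5-bis(allyloxy)-4-methoxyphenol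
Product: 15 methyl (E)-3-[3,5-bis(allyloxy)-4-methoxyphenoxy]-3-[4-(allyloxy)-3,5-bis(3-methylbut-2-enyl)phenyl]-2-methoxyacrylate
Conditions: Cs2CO3, DMF, rt → 50 °C, argon
Reagents that add atoms: none
Why: nucleophilic vinylic substitution by addition–elimination, in which the phenoxide adds to the β-carbon of the triflyloxyacrylate and the ester-stabilised carbanion expels triflate, expected with retention of geometry.

Step 10
Reactants: 15 methyl (E)-3-[3,5-bis(allyloxy)-4-methoxyphenoxy]-3-[4-(allyloxy)-3,5-bis(3-methylbut-2-enyl)phenyl]-2-methoxyacrylate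
Product: 16 (E)-3-[3,5-bis(allyloxy)-4-methoxyphenoxy]-3-[4-(allyloxy)-3,5-bis(3-methylbut-2-enyl)phenyl]-2-methoxyacrylic acid
Conditions: LiOH, THF/H2O, 40 °C; then cold 0.5 M HCl to pH 3–4
Reagents that add atoms: lithium hydroxide, [Li+].[OH-]
Why: saponification of the methyl ester at the acyl carbon; methanol is left out and the β-carbon is fully substituted and carries two donors, so displacement of the aryloxy group by conjugate addition should not compete.

Step 11
Reactants: 16 (E)-3-[3,5-bis(allyloxy)-4-methoxyphenoxy]-3-[4-(allyloxy)-3,5-bis(3-methylbut-2-enyl)phenyl]-2-methoxyacrylic acid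
Product: 18 5,7-bis(allyloxy)-2-[4-(allyloxy)-3,5-bis(3-methylbut-2-enyl)phenyl]-3,6-dimethoxychromen-4-one, via acyl trifluoroacetate 17 (not isolated)
Conditions: TFAA (1.2 equiv), CH2Cl2, −20 → 0 °C; aq. NaHCO3 quench
Reagents that add atoms: trifluoroacetic anhydride, O=C(OC(=O)C(F)(F)F)C(F)(F)F (its trifluoroacetyl group is carried only by intermediate 17 and leaves again on ring closure)
Why: TFAA converts acid 16 into acyl trifluoroacetate 17, whose carbonyl carbon (an acylium equivalent) is attacked by the ring A carbon ortho to the ether oxygen; loss of trifluoroacetate and of the ring proton then gives the C4–C4a bond and the 4-pyranone. The closest known reaction is the Ruhemann chromone and flavone synthesis, an intramolecular Friedel–Crafts acylation of a β-aryloxyacrylic acid, run here with the mixed-anhydride activation used to close 2-aryloxybenzoic acids to xanthones. Ring C closes in a 6-exo-trig mode at the anhydride carbonyl (6-exo-dig if the free acylium ion intervenes), with the arene double bond inside the new ring. No stereocentre is formed, and the alkene geometry should not be critical, because the acylium ion has a ketene–oxocarbenium resonance form with a single C2–C3 bond, so a Z isomer can rotate into the reactive E arrangement. The step needs site selectivity for ring A over the ortho carbon of ring B (which would give an indenone): the attacked carbon is ortho to O1, ortho to the C5 allyloxy group and para to the C7 allyloxy group, whereas ring B offers only an alkyl-flanked carbon meta to its ether, and the symmetry of ring A removes any regiochemical choice. Chemoselectivity towards the prenyl and allyl alkenes rests on near-stoichiometric anhydride at low temperature, so that only about two equivalents of dilute trifluoroacetic acid are present, and on the stability of allyl ethers to that acid.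

Step 12
Reactants: 18 5,7-bis(allyloxy)-2-[4-(allyloxy)-3,5-bis(3-methylbut-2-enyl)phenyl]-3,6-dimethoxychromen-4-one
Product: 19 5,7-dihydroxy-2-[4-hydroxy-3,5-bis(3-methylbut-2-enyl)phenyl]-3,6-dimethoxychromen-4-one (CNP0236361.0)
Conditions: Pd(PPh3)4 (5 mol%), morpholine (excess), THF, rt
Reagents that add atoms: none
Why: Tsuji–Trost-type deallylation, in which zerovalent palladium ionises each aryl allyl ether to a π-allylpalladium phenoxide and morpholine captures the allyl group; the neutral conditions should leave the C-prenyl groups and the acid-sensitive ortho-prenylphenol intact.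

Compound list
1 | methyl 4-hydroxybenzoate | COC(=O)c1ccc(O)cc1 | starting material
2 | prenyl bromide (1-bromo-3-methylbut-2-ene) | CC(C)=CCBr | starting material
3 | methyl 4-hydroxy-3-(3-methylbut-2-enyl)benzoate | COC(=O)c1ccc(O)c(CC=C(C)C)c1 | intermediate (not isolated)
4 | methyl 4-hydroxy-3,5-bis(3-methylbut-2-enyl)benzoate | COC(=O)c1cc(CC=C(C)C)c(O)c(CC=C(C)C)c1 | intermediate
5 | methyl 4-(allyloxy)-3,5-bis(3-methylbut-2-enyl)benzoate | COC(=O)c1cc(CC=C(C)C)c(OCC=C)c(CC=C(C)C)c1 | intermediate
6 | methyl methoxyacetate | COCC(=O)OC | starting material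
7 | methyl 3-[4-(allyloxy)-3,5-bis(3-methylbut-2-enyl)phenyl]-2-methoxy-3-oxopropanoate (racemic) | COC(=O)C(OC)C(=O)c1cc(CC=C(C)C)c(OCC=C)c(CC=C(C)C)c1 | intermediate
8 | methyl (E)-3-[4-(allyloxy)-3,5-bis(3-methylbut-2-enyl)phenyl]-2-methoxy-3-(trifluoromethylsulfonyloxy)acrylate | COC(=O)/C(OC)=C(OS(=O)(=O)C(F)(F)F)/c1cc(CC=C(C)C)c(OCC=C)c(CC=C(C)C)c1 | intermediate
9 | methyl 3,5-dihydroxy-4-methoxybenzoate | COC(=O)c1cc(O)c(OC)c(O)c1 | starting material
10 | methyl 3,5-bis(allyloxy)-4-methoxybenzoate | COC(=O)c1cc(OCC=C)c(OC)c(OCC=C)c1 | intermediate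
11 | [3,5-bis(allyloxy)-4-methoxyphenyl]methanol | OCc1cc(OCC=C)c(OC)c(OCC=C)c1 | intermediate
12 | 3,5-bis(allyloxy)-4-methoxybenzaldehyde | O=Cc1cc(OCC=C)c(OC)c(OCC=C)c1 | intermediate
13 | 3,5-bis(allyloxy)-4-methoxyphenyl formate | O=COc1cc(OCC=C)c(OC)c(OCC=C)c1 | intermediate (not isolated)
14 | 3,5-bis(allyloxy)-4-methoxyphenol | Oc1cc(OCC=C)c(OC)c(OCC=C)c1 | intermediate
15 | methyl (E)-3-[3,5-bis(allyloxy)-4-methoxyphenoxy]-3-[4-(allyloxy)-3,5-bis(3-methylbut-2-enyl)phenyl]-2-methoxyacrylate | COC(=O)/C(OC)=C(Oc1cc(OCC=C)c(OC)c(OCC=C)c1)/c1cc(CC=C(C)C)c(OCC=C)c(CC=C(C)C)c1 | intermediate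
16 | (E)-3-[3,5-bis(allyloxy)-4-methoxyphenoxy]-3-[4-(allyloxy)-3,5-bis(3-methylbut-2-enyl)phenyl]-2-methoxyacrylic acid | OC(=O)/C(OC)=C(Oc1cc(OCC=C)c(OC)c(OCC=C)c1)/c1cc(CC=C(C)C)c(OCC=C)c(CC=C(C)C)c1 | intermediate
17 | (E)-3-[3,5-bis(allyloxy)-4-methoxyphenoxy]-3-[4-(allyloxy)-3,5-bis(3-methylbut-2-enyl)phenyl]-2-methoxyacrylic trifluoroacetic anhydride | O=C(OC(=O)C(F)(F)F)/C(OC)=C(Oc1cc(OCC=C)c(OC)c(OCC=C)c1)/c1cc(CC=C(C)C)c(OCC=C)c(CC=C(C)C)c1 | intermediate (not isolated)
18 | 5,7-bis(allyloxy)-2-[4-(allyloxy)-3,5-bis(3-methylbut-2-enyl)phenyl]-3,6-dimethoxychromen-4-one | C=CCOc1cc2oc(-c3cc(CC=C(C)C)c(OCC=C)c(CC=C(C)C)c3)c(OC)c(=O)c2c(OCC=C)c1OC | intermediate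
19 | 5,7-dihydroxy-2-[4-hydroxy-3,5-bis(3-methylbut-2-enyl)phenyl]-3,6-dimethoxychromen-4-one | COc1c(O)cc2oc(-c3cc(CC=C(C)C)c(O)c(CC=C(C)C)c3)c(OC)c(=O)c2c1O | target

Total step count: 12. Longest linear sequence: 8 steps (steps 1–4 followed by 9–12; the ring A branch, steps 5–8 followed by 9–12, is equally long).

Steps most likely to fail

Step 11. The trifluoroacetic acid set free may add to or cyclise the prenyl alkenes, or the very electron-rich ring A may be trifluoroacetylated before it is acylated intramolecularly. The fallback closes the same C4–C4a bond with an aryl anion instead of an acylium ion. From phenol 14, N-bromosuccinimide (1.0 equiv) in CH2Cl2 at −78 °C should brominate one of the two equivalent ortho carbons to give 2-bromo-3,5-bis(allyloxy)-4-methoxyphenol F1. This is joined to enol triflate 8 as in step 9 (Cs2CO3, DMF) to give methyl (E)-3-[2-bromo-3,5-bis(allyloxy)-4-methoxyphenoxy]-3-[4-(allyloxy)-3,5-bis(3-methylbut-2-enyl)phenyl]-2-methoxyacrylate F2. Bromine–lithium exchange with tert-butyllithium (2 equiv) in THF at −100 °C should then let the aryllithium attack the neighbouring methyl ester with loss of methoxide (Parham cyclisation). The route is rejoined at chromone 18 and steps 10 and 11 are bypassed. This variant needs the E isomer, since no equilibration is available under anionic conditions.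

Step 9. The phenoxide may attack the sulfur of the triflate and take over the triflyl group instead of adding to the β-carbon, or addition to the donor-substituted acrylate may be too slow. The fallback sets out from keto ester 7: Ph3P/C2Cl6/Et3N in MeCN (enol chlorination through a chlorophosphonium salt) should give methyl (E)-3-[4-(allyloxy)-3,5-bis(3-methylbut-2-enyl)phenyl]-3-chloro-2-methoxyacrylate F3, whose halide leaving group cannot be transferred to the phenoxide. Reaction of this vinyl chloride with 14 and Cs2CO3 in DMF at 60 °C, the chlorocinnamate variant of the Ruhemann aryloxyacrylate synthesis, returns to the route at ester 15.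

Step 1. Alkylation at oxygen may compete with alkylation at carbon, and the second ortho alkylation may stay incomplete, so that mono-prenylated and O-prenylated material dominate. The fallback fixes both positions with halogens first. From 1, N-iodosuccinimide (2.2 equiv) with catalytic trifluoroacetic acid in MeCN gives methyl 4-hydroxy-3,5-diiodobenzoate F4. A double Stille coupling with tributyl(3-methylbut-2-enyl)stannane and Pd(PPh3)4 (zerovalent palladium) in DMF at 90 °C should then deliver both prenyl groups at the iodinated carbons, returning to the route at 4.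

Further compounds
F1 | step 11 | 2-bromo-3,5-bis(allyloxy)-4-methoxyphenol | Oc1cc(OCC=C)c(OC)c(OCC=C)c1Br
F2 | step 11 | methyl (E)-3-[2-bromo-3,5-bis(allyloxy)-4-methoxyphenoxy]-3-[4-(allyloxy)-3,5-bis(3-methylbut-2-enyl)phenyl]-2-methoxyacrylate | COC(=O)/C(OC)=C(Oc1cc(OCC=C)c(OC)c(OCC=C)c1Br)/c1cc(CC=C(C)C)c(OCC=C)c(CC=C(C)C)c1
F3 | step 9 | methyl (E)-3-[4-(allyloxy)-3,5-bis(3-methylbut-2-enyl)phenyl]-3-chloro-2-methoxyacrylate | COC(=O)/C(OC)=C(Cl)/c1cc(CC=C(C)C)c(OCC=C)c(CC=C(C)C)c1
F4 | step 1 | methyl 4-hydroxy-3,5-diiodobenzoate | COC(=O)c1cc(I)c(O)c(I)c1
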